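Labdane numbering is used. Ring B is cut at C5–C6 and C7–C8, which frees the C6H2–C7H(OH) bridge as a vinylboron unit. The feature exploited is that C7 is a carbinol carbon bonded to the sp2 carbon C8, while C6 is a methylene on C5. This is the exact imprint of a 1,2-dicarbofunctionalised vinylboronate. One enantioselective palladium-catalysed conjunctive cross-coupling joins the ring A enol triflate (C5), vinyl-B(pin) (C6, C7) and an alkenyllithium (C8, C9, C11, C12, C17), making both bonds and setting C7. Its precursor is a bis(alkenyl)borate plus a monocyclic triflate. C7 then steers a cation–olefin closure of C9–C10. Singlet oxygen and a Wittig reaction build the dioxepine.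

Key step: step 4

Assumption: the antipode of the ferrocenyl bisphosphine in step 4 is chosen that gives the 7R configuration drawn (both antipodes are sold), and C15 of the peroxyhemiacetal is taken to equilibrate to the configuration of the target.

Step 1
Reactants: 1 2,2,6-trimethylcyclohexanone (racemic)
Product: 3 2,6,6-trimethylcyclohex-1-en-1-yl trifluoromethanesulfonate, via lithium enolate 2 (not isolated)
Conditions: LDA, THF, −78 to 0 °C; PhNTf2, 0 °C to rt
Reagents that add atoms: N-phenylbis(trifluoromethanesulfonimide), O=S(=O)(N(c1ccccc1)S(=O)(=O)C(F)(F)F)C(F)(F)F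
Why: The only enolisable position of 1 is C10–H, so deprotonation gives a single tetrasubstituted enolate, and its O-sulfonylation (enol triflate formation) fixes the C5=C10 double bond and erases the stereocentre of 1.

Step 2
Reactants: 4 pent-3-yn-1-ol
Product: 5 trimethyl(pent-3-yn-1-yloxy)silane
Conditions: TMSCl, Et3N, CH2Cl2, 0 °C
Reagents that add atoms: chlorotrimethylsilane, C[Si](C)(C)Cl
Why: Silyl ether protection masks the acidic OH for the organometallic steps, and the group is labile enough to fall off in the basic work-up of step 4.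

Step 3
Reactants: 5 trimethyl(pent-3-yn-1-yloxy)silane
Product: 7 [(3E)-4-iodopent-3-en-1-yl]oxy(trimethyl)silane, via alkenylzirconocene chloride 6 (not isolated)
Conditions: Cp2Zr(H)Cl, THF, rt; I2, 0 °C
Reagents that add atoms: iodine, II
Why: Syn hydrozirconation places zirconium on the less hindered, methyl-bearing alkyne carbon (C8), and iodinolysis with retention gives the E iodide with C17 cis to C11, the geometry that later makes C11 equatorial.

Step 4
Reactants: 7 [(3E)-4-iodopent-3-en-1-yl]oxy(trimethyl)silane; 8 4,4,5,5-tetramethyl-2-vinyl-1,3,2-dioxaborolane (vinyl-B(pin)); 3 2,6,6-trimethylcyclohex-1-en-1-yl trifluoromethanesulfonate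
Product: 12 (3E,5R)-4-methyl-6-(2,6,6-trimethylcyclohex-1-en-1-yl)hex-3-ene-1,5-diol, via alkenyllithium 9 (not isolated), via lithium bis(alkenyl)borate 10 (not isolated), via allylboronate 11 (not isolated)
Conditions: 7, t-BuLi, Et2O, −78 °C; 8, −78 °C to rt; solvent change to THF; 3, KOTf, Pd(OAc)2 (3 mol %), 2,2'-bis[α-(dimethylamino)benzyl]-1,1'-bis[bis(4-methoxy-3,5-dimethylphenyl)phosphino]ferrocene (MandyPhos type, single enantiomer, 3.6 mol %), 60 °C; then 3 M NaOH, 30 % H2O2, 0 °C to rt
Reagents that add atoms: vinyl-B(pin) 8, C=CB1OC(C)(C)C(C)(C)O1; hydrogen peroxide, OO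
Why: Oxidative addition of 3 to zerovalent palladium gives a cationic alkenyl complex of divalent palladium that binds the unsubstituted vinyl group of borate 10; this triggers a 1,2-metallate shift in which the trisubstituted alkenyl group moves from boron to C7 (C7–C8 bond) anti to palladium, and reductive elimination from the alkyl(alkenyl)palladium then forms C5–C6. The reaction type is the enantioselective conjunctive cross-coupling of bis(alkenyl)borates with C(sp2) triflates, which gives α-chiral allylboronates. No ring is closed in this step. The only new stereocentre, C7, is set by the chiral bisphosphine, which selects the face of the vinyl group that binds palladium, and the stereoretentive oxidation of the C–B bond carries it into the alcohol. Conjunctive coupling must win over direct alkenyl transfer (Suzuki–Miyaura pathway) and the right olefin must react: the non-coordinating triflate (KOTf removes iodide) keeps palladium cationic and π-acidic, and the vinyl group is far less hindered than the trisubstituted alkenyl group, which therefore migrates with retention of its geometry. The basic peroxide work-up also cleaves the trimethylsilyl ether.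

Step 5
Reactants: 12 (3E,5R)-4-methyl-6-(2,6,6-trimethylcyclohex-1-en-1-yl)hex-3-ene-1,5-diol
Product: 13 (3E,5R)-4-methyl-6-(2,6,6-trimethylcyclohex-1-en-1-yl)hex-3-ene-1,5-diyl diacetate
Conditions: Ac2O, pyridine, DMAP (cat.), CH2Cl2, rt
Reagents that add atoms: acetic anhydride, CC(=O)OC(C)=O
Why: Acylation makes the C12 oxygen non-nucleophilic, lowers the basicity of the C8=C9 olefin, and installs at C7 the participating group needed in step 6.

Step 6
Reactants: 13 (3E,5R)-4-methyl-6-(2,6,6-trimethylcyclohex-1-en-1-yl)hex-3-ene-1,5-diyl diacetate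
Product: 15 8α-hydroxy-13,14,15,16-tetranorlabdane-7α,12-diyl diacetate, via dioxolanylium ion 14 (not isolated)
Conditions: ClSO3H, 2-nitropropane, −78 °C; then aq. NaHCO3
Reagents that add atoms: water, O
Why: Proton-initiated cation–olefin (polyene-type) cyclisation: the electron-rich tetrasubstituted ring A olefin is protonated at C5 in preference to the acetate-deactivated C8=C9 olefin, the C10 cation is attacked by C9 through a chair-like transition state (trans fusion with 5α-H and 10β-CH3, and the E olefin puts C11 equatorial and 9-H α), allylic 1,2-strain with C17 holds the C7 acetate pseudo-axial so that C7 dictates the absolute sense, and this axial acetate traps the C8 cation from the α face as ion 14, whose hydrolysis gives the axial 7α-acetate and the equatorial 8α-alcohol.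

Step 7
Reactants: 15 8α-hydroxy-13,14,15,16-tetranorlabdane-7α,12-diyl diacetate
Product: 16 13,14,15,16-tetranorlabd-8(17)-ene-7α,12-diyl diacetate
Conditions: SOCl2, pyridine, CH2Cl2, −78 to −20 °C
Reagents that add atoms: none
Why: Dehydration through the chlorosulfite (E2 elimination): the equatorial leaving group on C8 has no anti-periplanar ring hydrogen at C7 or C9, so only a hydrogen of the axial C17 methyl group can be lost and the exocyclic 8(17)-olefin should form.

Step 8
Reactants: 16 13,14,15,16-tetranorlabd-8(17)-ene-7α,12-diyl diacetate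
Product: 17 13,14,15,16-tetranorlabd-8(17)-ene-7α,12-diol
Conditions: K2CO3, MeOH, rt to 40 °C
Reagents that add atoms: none
Why: Base-catalysed transesterification (methanolysis) removes both acetates without touching the olefin or any stereocentre.

Step 9
Reactants: 17 13,14,15,16-tetranorlabd-8(17)-ene-7α,12-diol
Product: 18 7α-hydroxy-13,14,15,16-tetranorlabd-8(17)-en-12-al
Conditions: TEMPO (cat.), PhI(OAc)2, CH2Cl2, rt
Reagents that add atoms: none
Why: The oxoammonium (TEMPO) oxidation is sterically selective for the primary C12 alcohol over the hindered axial secondary C7 alcohol and stops at the aldehyde.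

Step 10
Reactants: 18 7α-hydroxy-13,14,15,16-tetranorlabd-8(17)-en-12-al
Product: 19 (11Z)-7α,12-bis(triethylsilyloxy)-13,14,15,16-tetranorlabda-8(17),11-diene
Conditions: TESOTf, Et3N, CH2Cl2, −78 to 0 °C
Reagents that add atoms: triethylsilyl trifluoromethanesulfonate, CC[Si](CC)(CC)OS(=O)(=O)C(F)(F)F
Why: Soft enolisation with a silyl triflate and an amine converts the aldehyde into its silyl enol ether (Z isomer expected to prevail, and both isomers lead to the same C11 centre) and protects 7-OH in the same operation.

Step 11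
Reactants: 19 (11Z)-7α,12-bis(triethylsilyloxy)-13,14,15,16-tetranorlabda-8(17),11-diene
Product: 20 (11R)-7α-triethylsilyloxy-11-(triethylsilylperoxy)-13,14,15,16-tetranorlabd-8(17)-en-12-al
Conditions: O2, 5,10,15,20-tetraphenylporphyrin (cat.), visible light, CH2Cl2, −78 °C
Reagents that add atoms: dioxygen, O=O
Why: In a silatropic Schenck ene reaction singlet oxygen attacks the electron-rich silyl enol ether far faster than the 1,1-disubstituted C8=C17 olefin (oxygen adds to C11, silicon shifts to the distal oxygen, C12 returns to the aldehyde); allylic 1,3-strain keeps 9-H in the olefin plane, and attack from the face flanked by the flat C8=C17 unit, away from quaternary C10, should give the C11 arrangement of the target.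

Step 12
Reactants: 21 [2-(1,3-dioxolan-2-yl)ethyl]triphenylphosphonium bromide
Product: 23 3-(1,3-dioxolan-2-yl)-2-(triphenyl-λ5-phosphanylidene)propanal, via phosphorane 22 (not isolated)
Conditions: KOtBu, THF, 0 °C; HCO2Et, 0 °C to rt
Reagents that add atoms: ethyl formate, CCOC=O
Why: C-formylation of a phosphorus ylide by a formate ester gives, after loss of ethanol, the stabilised formyl ylide that carries C13 to C16 with C15 masked as an acetal.

Step 13
Reactants: 20 (11R)-7α-triethylsilyloxy-11-(triethylsilylperoxy)-13,14,15,16-tetranorlabd-8(17)-en-12-al; 23 3-(1,3-dioxolan-2-yl)-2-(triphenyl-λ5-phosphanylidene)propanal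
Product: 24 (11S,12E)-15,15-ethylenedioxy-7α-triethylsilyloxy-11-(triethylsilylperoxy)labda-8(17),12-dien-16-al
Conditions: toluene, 45 °C
Reagents that add atoms: none
Why: The Wittig reaction of a stabilised α-branched formyl ylide is E-selective (C11 trans to the formyl group, cis to C14), and its neutral conditions leave the O–O bond and the acidic C11–H untouched.

Step 14
Reactants: 24 (11S,12E)-15,15-ethylenedioxy-7α-triethylsilyloxy-11-(triethylsilylperoxy)labda-8(17),12-dien-16-al
Product: 26 (11S,15S)-7α,15-dihydroxy-11,15-epidioxylabda-8(17),12-dien-16-al (target CNP0269954.1), via hydroperoxy dialdehyde 25 (not isolated)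
Conditions: 1 M aq. HCl, THF, 0 °C to rt
Reagents that add atoms: water, O
Why: Acid hydrolysis removes both triethylsilyl groups and the dioxolane, and the freed C11 hydroperoxide adds to the C15 aldehyde (peroxyhemiacetal formation, possible because C11 and C14 are cis on the E enal) to close the 1,2-dioxepine, with the reversible C15 centre settling in the more stable, anomerically favoured configuration.

Compound list
1 | 2,2,6-trimethylcyclohexanone | CC1CCCC(C)(C)C1=O | starting material
2 | lithium 2,6,6-trimethylcyclohex-1-en-1-olate | CC1=C([O-])C(C)(C)CCC1.[Li+] | intermediate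
3 | 2,6,6-trimethylcyclohex-1-en-1-yl trifluoromethanesulfonate | CC1=C(OS(=O)(=O)C(F)(F)F)C(C)(C)CCC1 | intermediate
4 | pent-3-yn-1-ol | CC#CCCO | starting material
5 | trimethyl(pent-3-yn-1-yloxy)silane | CC#CCCO[Si](C)(C)C | intermediate
6 | (E)-alkenylzirconocene chloride (Zr on C8, trans to C11) | C/C(=C\CCO[Si](C)(C)C)[Zr](Cl)(C1C=CC=C1)C1C=CC=C1 | intermediate
7 | [(3E)-4-iodopent-3-en-1-yl]oxy(trimethyl)silane | C/C(I)=C\CCO[Si](C)(C)C | intermediate
8 | 4,4,5,5-tetramethyl-2-vinyl-1,3,2-dioxaborolane | C=CB1OC(C)(C)C(C)(C)O1 | starting material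
9 | (Z)-5-(trimethylsilyloxy)pent-2-en-2-yllithium | C/C([Li])=C\CCO[Si](C)(C)C | intermediate
10 | lithium vinyl[(Z)-5-(trimethylsilyloxy)pent-2-en-2-yl]pinacolatoborate | [Li+].C=C[B-]1(/C(C)=C/CCO[Si](C)(C)C)OC(C)(C)C(C)(C)O1 | intermediate
11 | C7 pinacol allylboronate (boron in the place of the later 7-OH, E olefin, 12-OTMS) | CC1=C(C[C@@H](B2OC(C)(C)C(C)(C)O2)/C(C)=C/CCO[Si](C)(C)C)C(C)(C)CCC1 | intermediate
12 | (3E,5R)-4-methyl-6-(2,6,6-trimethylcyclohex-1-en-1-yl)hex-3-ene-1,5-diol | CC1=C(C[C@@H](O)/C(C)=C/CCO)C(C)(C)CCC1 | intermediate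
13 | (3E,5R)-4-methyl-6-(2,6,6-trimethylcyclohex-1-en-1-yl)hex-3-ene-1,5-diyl diacetate | CC1=C(C[C@@H](OC(C)=O)/C(C)=C/CCOC(C)=O)C(C)(C)CCC1 | intermediate
14 | 7α,8α-bridged 2-methyl-1,3-dioxolan-2-ylium ion of the trans-decalin, chlorosulfate | C[C@@]12OC(C)=[O+][C@@H]1C[C@H]3C(C)(C)CCC[C@]3(C)[C@H]2CCOC(C)=O.[O-]S(=O)(=O)Cl | intermediate
15 | 8α-hydroxy-13,14,15,16-tetranorlabdane-7α,12-diyl diacetate | C[C@@]1(O)[C@H](OC(C)=O)C[C@H]2C(C)(C)CCC[C@]2(C)[C@H]1CCOC(C)=O | intermediate
16 | 13,14,15,16-tetranorlabd-8(17)-ene-7α,12-diyl diacetate | C=C1[C@H](OC(C)=O)C[C@H]2C(C)(C)CCC[C@]2(C)[C@H]1CCOC(C)=O | intermediate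
17 | 13,14,15,16-tetranorlabd-8(17)-ene-7α,12-diol | C=C1[C@H](O)C[C@H]2C(C)(C)CCC[C@]2(C)[C@H]1CCO | intermediate
18 | 7α-hydroxy-13,14,15,16-tetranorlabd-8(17)-en-12-al | C=C1[C@H](O)C[C@H]2C(C)(C)CCC[C@]2(C)[C@H]1CC=O | intermediate
19 | (11Z)-7α,12-bis(triethylsilyloxy)-13,14,15,16-tetranorlabda-8(17),11-diene | C=C1[C@H](O[Si](CC)(CC)CC)C[C@H]2C(C)(C)CCC[C@]2(C)[C@H]1/C=C\O[Si](CC)(CC)CC | intermediate
20 | (11R)-7α-triethylsilyloxy-11-(triethylsilylperoxy)-13,14,15,16-tetranorlabd-8(17)-en-12-al | C=C1[C@H](O[Si](CC)(CC)CC)C[C@H]2C(C)(C)CCC[C@]2(C)[C@H]1[C@@H](OO[Si](CC)(CC)CC)C=O | intermediate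
21 | [2-(1,3-dioxolan-2-yl)ethyl]triphenylphosphonium bromide | [Br-].C1COC(CC[P+](c2ccccc2)(c2ccccc2)c2ccccc2)O1 | starting material
22 | [2-(1,3-dioxolan-2-yl)ethylidene]triphenylphosphorane | C1COC(CC=P(c2ccccc2)(c2ccccc2)c2ccccc2)O1 | intermediate
23 | 3-(1,3-dioxolan-2-yl)-2-(triphenyl-λ5-phosphanylidene)propanal | O=CC(CC1OCCO1)=P(c1ccccc1)(c1ccccc1)c1ccccc1 | intermediate
24 | (11S,12E)-15,15-ethylenedioxy-7α-triethylsilyloxy-11-(triethylsilylperoxy)labda-8(17),12-dien-16-al | C=C1[C@H](O[Si](CC)(CC)CC)C[C@H]2C(C)(C)CCC[C@]2(C)[C@H]1[C@@H](OO[Si](CC)(CC)CC)/C=C(/C=O)CC3OCCO3 | intermediate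
25 | (11S,12E)-11-hydroperoxy-7α-hydroxylabda-8(17),12-diene-15,16-dial | C=C1[C@H](O)C[C@H]2C(C)(C)CCC[C@]2(C)[C@H]1[C@@H](OO)/C=C(/C=O)CC=O | intermediate
26 | (11S,15S)-7α,15-dihydroxy-11,15-epidioxylabda-8(17),12-dien-16-al | C=C1[C@H](O)C[C@H]2C(C)(C)CCC[C@]2(C)[C@H]1[C@@H]1C=C(C=O)C[C@@H](O)OO1 | target

Total step count: 14. Longest linear sequence: 12 steps (from 4 through steps 2 to 11, 13 and 14).

Steps most likely to fail

Step 4. The hindered alkenylpalladium complex may bind the borate too slowly. Direct alkenyl transfer, protodeboronation or loss of enantioselectivity could then take over. The fallback sets out from 3 and 7 and comes back at 12, and it makes the two bonds one after the other. Suzuki–Miyaura coupling of 3 with (E)-2-ethoxyvinylboronic acid pinacol ester (Pd(PPh3)4, K3PO4, dioxane/water) gives 2-[(E)-2-ethoxyvinyl]-1,3,3-trimethylcyclohexene F1. Mild acid hydrolysis gives (2,6,6-trimethylcyclohex-1-en-1-yl)acetaldehyde F2. The alkenylzinc reagent made from 7 (t-BuLi, then ZnBr2) is added to F2 under catalysis by (−)-3-exo-morpholinoisoborneol to give the (R)-allylic alcohol trimethylsilyl ether F3. K2CO3 in methanol then gives 12.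

Step 6. The strong acid may ionise the allylic C7 acetate. The pseudo-equatorial acetate transition state may compete, which would give poor facial selectivity. The C8 cation may also lose a proton unselectively before the acetate traps it. The fallback sets out from 11 (isolated by leaving out the peroxide work-up of step 4) and comes back at 17, and it uses boron instead of oxygen as the terminating group. Under the same proton initiation the pseudo-axial C7–B bond is lost anti to the incoming C10 (SE2′ termination, with the same transfer of chirality). After work-up this gives 13,14,15,16-tetranorlabd-7-en-12-ol F4. Buffered mCPBA epoxidises the α face, away from the 10β-methyl group, to give 7α,8α-epoxy-13,14,15,16-tetranorlabdan-12-ol F5. Al(OiPr)3 in refluxing toluene isomerises the epoxide toward the C17 methyl group to the 7α-hydroxy-8(17)-ene 17.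

Step 13. Olefination of the hindered α-peroxy aldehyde by the sluggish branched ylide may be slow. Thermal or base-induced fragmentation of the peroxide (loss of C11–H, O–O cleavage) would then compete. The fallback sets out from 18 and comes back at 24. It reverses the order, so that steps 10 and 11 are also bypassed. The Wittig reaction of the unhindered aldehyde 18 with 23 gives (12E)-15,15-ethylenedioxy-7α-hydroxylabda-8(17),12-dien-16-al F6. TESOTf and Et3N give the 7-O-silylated 16-silyloxy-11,13(16)-diene F7. Singlet oxygen then adds at the γ-carbon C11 with shift of silicon to the distal oxygen (vinylogous silatropic ene reaction, same facial argument as in step 11) to give 24.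

Further compounds
F1 | step 4 | 2-[(E)-2-ethoxyvinyl]-1,3,3-trimethylcyclohexene | CCO/C=C/C1=C(C)CCCC1(C)C
F2 | step 4 | (2,6,6-trimethylcyclohex-1-en-1-yl)acetaldehyde | CC1=C(CC=O)C(C)(C)CCC1
F3 | step 4 | (2R,3E)-3-methyl-6-(trimethylsilyloxy)-1-(2,6,6-trimethylcyclohex-1-en-1-yl)hex-3-en-2-ol | CC1=C(C[C@@H](O)/C(C)=C/CCO[Si](C)(C)C)C(C)(C)CCC1
F4 | step 6 | 13,14,15,16-tetranorlabd-7-en-12-ol | CC1=CC[C@H]2C(C)(C)CCC[C@]2(C)[C@H]1CCO
F5 | step 6 | 7α,8α-epoxy-13,14,15,16-tetranorlabdan-12-ol | C[C@@]12O[C@@H]1C[C@H]3C(C)(C)CCC[C@]3(C)[C@H]2CCO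
F6 | step 13 | (12E)-15,15-ethylenedioxy-7α-hydroxylabda-8(17),12-dien-16-al | C=C1[C@H](O)C[C@H]2C(C)(C)CCC[C@]2(C)[C@H]1C/C=C(/C=O)CC3OCCO3
F7 | step 13 | (11E,13(16)E)-15,15-ethylenedioxy-7α,16-bis(triethylsilyloxy)labda-8(17),11,13(16)-triene | C=C1[C@H](O[Si](CC)(CC)CC)C[C@H]2C(C)(C)CCC[C@]2(C)[C@H]1/C=C/C(CC3OCCO3)=C/O[Si](CC)(CC)CC
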